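The earlier runs and the new flask stem from a simulated flask on assumed constants.

At the reading at 5.0 min we want the target in two flasks, so we need a clock for turning the charge into target.

| flask | substrate | partner | temperature | remark | time |
|---|---|---|---|---|---|
| elm | 0.0091 M | 1.8 equiv | 20 °C | run made earlier |  |
| oak | 0.041 M | 1.8 equiv | 35 °C | run made earlier |  |
| dawn | 0.050 M | 1.80 equiv |  | at 25 °C until 1.5 min, from then on at 45 °C | 5.0 min |
| autumn | 0.015 M | 1.80 equiv |  | at 45 °C throughout | 5.0 min |

| run | time / min | target / % | substrate / % |
|---|---|---|---|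
| elm | 0.667 | 5.2 | 86.2 |
| elm | 1.33 | 13.3 | 75.4 |
| elm | 2.00 | 22.9 | 69.9 |
| elm | 3.00 | 31.5 | 57.8 |
| elm | 4.00 | 42.2 | 50.2 |
| oak | 0.200 | 11.2 | 80.6 |
| oak | 0.500 | 26.6 | 65.0 |
| oak | 1.00 | 47.7 | 43.9 |
| oak | 1.50 | 57.5 | 30.5 |
| oak | 2.50 | 72.4 | 17.3 |

(each reading ± 1 percentage point)

* the winner by amount of target, in percent of the substrate charged; "neither" if no more than 2 percentage points parts them (dawn / autumn / neither)
* how much target is there at the end, in percent of the substrate charged: dawn
* how much target is there at the end, in percent of the substrate charged: autumn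

- in percentages every species weighs as the substrate in it: one side product counts as two
- steps under discussion: substrate <-> tautomer; substrate + partner <-> isomer of the product; partner + tautomer -> target; substrate + target -> side product
- where the amount of substrate changes, what is given in equivalents or mol% on it follows

We take rate of target = k × substrate × partner and ask which k carries a flask from its charge to the fraction of that charge last read as target. Elm gives 0.161 M⁻¹ s⁻¹ and oak gives 0.157 M⁻¹ s⁻¹, so we carry their mean, the apparent second-order constant k = 0.159 M⁻¹ s⁻¹. Held at that value, it gives our own reckoning: 92.8 % of the charge as target in dawn, before any loss to side product, and 63.5 % in autumn.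

The forecast, for which “concentration decides the outcome”, names dawn, with 86 % (76 % to 93 %) for dawn, below our figure, and 65 % (54 % to 80 %) for autumn.

The flasks give 82.0 % in dawn and 74.8 % in autumn, so dawn wins.

    substrate ⇌ tautomer (K = 0.190, k = 0.00780 s⁻¹, Ea = 81.0 kJ mol⁻¹, ΔH = −51.0 kJ mol⁻¹)
    substrate + partner ⇌ isomer of the product (K = 34.0 M⁻¹, k = 0.00950 M⁻¹ s⁻¹, Ea = 60.0 kJ mol⁻¹, ΔH = −6.00 kJ mol⁻¹)
    partner + tautomer → target (k = 2.40 M⁻¹ s⁻¹, Ea = 45.0 kJ mol⁻¹)
    substrate + target → side product (k = 0.00690 M⁻¹ s⁻¹, Ea = 63.0 kJ mol⁻¹)
    (constants at 25 °C)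

Read backwards, autumn needs k = 0.233 M⁻¹ s⁻¹, more than the 0.159 M⁻¹ s⁻¹ we carried. So k is not one number across these flasks, and the equations show a fork inside it: a tautomer molecule either meets partner or falls back to substrate. Part of what autumn lacks at the reading is due to that fall-back together with the time given: without the step autumn stands at 98.4 %, and after 50.0 min it stands at 91.7 %.

Take autumn with 0.450 equiv of partner, now the limiting reagent by charge. Autumn's k gives 26.4 %, and the simulation gives 28.8 %.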